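**Retrosynthetic overview**
1. The target is a homoadamantane-type acylphloroglucinol. Ring A (C1–C2–C3–C4–C5–C9, a cyclohexane-1,3,5-trione) carries ring B (C1–C9–C5–C6–C7–C8), a seven-membered ring (C1–C2–C3–C11–C10–C7–C8) and a cyclopentane (C3–C11–C12–C13–C14).
2. The cyclopentane is closed last, by 5-exo attack of a tertiary C12 radical (made from a methyl ketone on C11) on a prenyl group on C3. This sets C13.
3. Key disconnection: C5–C6 and C7–C10 are formed in one radical cascade from a monocyclic trione. The enabling feature is that C5 lies between the C4 and C9 ketones, so a C5 radical is stabilised and electrophilic, while the C6=C7 vinyl group (on C8 at C1) and the C10=C11 enone (on C3) both sit 1,3 to it on the same face of ring A. The radical polarity therefore alternates along the cascade.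
4. The monocycle comes from 2,4,6-trihydroxybenzophenone. C1 is quaternised first (tetrachloro lock, O-prenylation/Claisen, unlock), then C5 is geranylated (Pd, desymmetrisation sets C1), C3 receives the enone (phosphine α-addition), C5 is chlorinated, and C3 is alkylated anti to the C8 group.
5. Order of ring formation: ring A (from the arene), then ring B plus the seven-membered ring (key step), then the cyclopentane.

Key step: step 9

Remark (locants, used for all compounds): C1 = benzoyl-bearing carbon; C2, C4, C9 = ring ketones; C3 = quaternary carbon between C2 and C4; C5 = geranyl-bearing carbon; C8 = CMe2, C7 = CH, C6 = CH2 (before step 9, C8–C7=C6 is the 2-methylbut-3-en-2-yl group); C10 (CH2) and C11 (CH) form the bridge C7–C10–C11–C3; C12 = CMe2, C13 = CH(iPr), C14 = CH2.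
Remark (tautomers and inconsequential centres): enolisable triones are written as one tautomer; C5 in 11 and 13 and the oxirane CH in 12–16 are carried as epimer mixtures, because the first becomes a planar radical in step 9 and the second is removed in step 11.

**Step 1**
Reactants: 1 2,4,6-trihydroxybenzophenone
Product: 2 4-benzoyl-2,2,6,6-tetrachloro-5-hydroxycyclohex-4-ene-1,3-dione (C3 and C5 as CCl2)
Conditions: SO2Cl2 (4.4 equiv), Et2O/CH2Cl2, 0 to 23 °C
Reagents that add atoms: sulfuryl chloride, ClS(Cl)(=O)=O
Why: Electrophilic chlorination of the phloroglucinol nucleus runs past the 3,5-dichloro stage to the gem-dichlorides, which makes C3 and C5 sp3 and leaves C1 of the 2-acyl-1,3-dione as the only enolisable ring carbon.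

**Step 2**
Reactants: 2 tetrachloro enol; 3 1-bromo-3-methylbut-2-ene (prenyl bromide)
Product: 5 2-benzoyl-4,4,6,6-tetrachloro-2-(2-methylbut-3-en-2-yl)cyclohexane-1,3,5-trione (achiral), via O-prenyl enol ether 4 (not isolated)
Conditions: Ag2O, PhH, 23 °C, dark; filter; PhMe, 100 °C
Reagents that add atoms: none
Why: Silver-assisted O-alkylation of the acidic triketone enol gives an allyl vinyl ether whose Claisen rearrangement ([3,3]) can only end at C1, because both flanking ring carbons are blocked; this installs the 2-methylbut-3-en-2-yl group and makes C1 quaternary.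

**Step 3**
Reactants: 5 tetrachloro trione
Product: 6 4-benzoyl-3,5-dihydroxy-4-(2-methylbut-3-en-2-yl)cyclohexa-2,5-dien-1-one (achiral, Cs-symmetric)
Conditions: Zn dust, sat. aq. NH4Cl/THF, 0 °C; used cold and at once
Reagents that add atoms: none
Why: Zinc reduction of α,α-dichloro-β-diketones (reductive dehalogenation) should remove the four blocking chlorines without touching the vinyl group or the benzoyl ketone; 6 is an ortho-dienone-type compound and is kept cold to avoid Cope or retro-Claisen shifts.

**Step 4**
Reactants: 6 Cs-symmetric dienone; 7 geranyl acetate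
Product: 8 (S)-6-benzoyl-2-[(2E)-3,7-dimethylocta-2,6-dien-1-yl]-3,5-dihydroxy-6-(2-methylbut-3-en-2-yl)cyclohexa-2,4-dien-1-one
Conditions: Pd2(dba)3·CHCl3 (2.5 mol %), DACH-phenyl Trost ligand (7.5 mol %; whichever antipode delivers (S)-8), Et3N, 7 (0.8 equiv), CH2Cl2, −20 °C
Reagents that add atoms: none
Why: Proposed new method: C-allylation of a cyclic 1,3-dione enolate at the unsubstituted terminus of the π-geranyl-palladium complex (Tsuji–Trost) is standard, but here the chiral ligand must tell apart the two enantiotopic enol carbons C3 and C5 of the Cs-symmetric nucleophile, and this choice fixes the configuration of C1; the closest known reaction types are Pd-catalysed asymmetric allylic alkylation with prochiral 1,3-dicarbonyl nucleophiles and Pd-catalysed desymmetrisation of meso substrates.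

**Step 5**
Reactants: 8 geranyl dienone; 9 but-3-yn-2-one
Product: 10 (S)-6-benzoyl-2-geranyl-3,5-dihydroxy-6-(2-methylbut-3-en-2-yl)-4-(3-oxobut-1-en-2-yl)cyclohexa-2,4-dien-1-one
Conditions: PPh3 (20 mol %), PhMe, 23 °C
Reagents that add atoms: none
Why: Phosphine-catalysed α-addition (umpolung addition) of a 1,3-dicarbonyl C–H to an ynone: PPh3 adds to the alkynone, the zwitterion deprotonates the enol, and the enolate attacks the α-carbon of the vinylphosphonium ion through the unsubstituted C3 rather than the geranyl-bearing C5.

**Step 6**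
Reactants: 10 enone dienol
Product: 11 2-benzoyl-6-chloro-6-geranyl-3-hydroxy-2-(2-methylbut-3-en-2-yl)-4-(3-oxobut-1-en-2-yl)cyclohex-3-ene-1,5-dione (C5 epimers)
Conditions: N-chlorosuccinimide (1.05 equiv), CH2Cl2, −20 to 0 °C
Reagents that add atoms: N-chlorosuccinimide, O=C1CCC(=O)N1Cl
Why: Electrophilic α-chlorination of a 2-alkyl-1,3-dione enol should take place at the more electron-rich, alkyl-substituted C5 rather than at C3, which carries the electron-poor enone; the chlorine blocks C5 for step 8 and is the radical precursor for step 9.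

**Step 7**
Reactants: 3 prenyl bromide
Product: 12 2-(bromomethyl)-3,3-dimethyloxirane (racemic)
Conditions: m-CPBA, NaHCO3, CH2Cl2, 0 °C
Reagents that add atoms: m-chloroperbenzoic acid, OOC(=O)c1cccc(Cl)c1
Why: Prilezhaev epoxidation of the trisubstituted alkene.

**Step 8**
Reactants: 11 C5-chloro enol; 12 epoxy bromide
Product: 13 2-benzoyl-6-chloro-4-[(3,3-dimethyloxiran-2-yl)methyl]-6-geranyl-2-(2-methylbut-3-en-2-yl)-4-(3-oxobut-1-en-2-yl)cyclohexane-1,3,5-trione (enone arm on C3 cis to the C8 group on C1)
Conditions: Cs2CO3, n-Bu4NI (cat.), DMF, 0 to 23 °C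
Reagents that add atoms: none
Why: C-alkylation of the last enolisable position (C3) of the triketone enolate, as in exhaustive C-alkylation of phloroglucinol-derived triones; the electrophile should enter anti to the bulky tert-alkyl group on C1, which places the enone arm cis to it, and carrying the prenyl group as its epoxide removes the electron-rich alkene that would otherwise capture the C5 radical by 5-exo closure in step 9.

**Step 9**
Reactants: 13 monocyclic chloro trione
Product: 14 homoadamantane trione with acetyl at C11 (H on the C6 side), (3,3-dimethyloxiran-2-yl)methyl at C3, benzoyl at C1, geranyl at C5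
Conditions: Bu3SnH (1.3 equiv) and AIBN (0.2 equiv) by syringe pump over 8 h, PhH (0.005 M), 80 °C
Reagents that add atoms: none
Why: Bu3Sn• abstracts chlorine from the tertiary α-chloro-1,3-diketone to give an electrophilic C5 radical stabilised by the C4 and C9 carbonyls, which attacks the vinyl terminus C6 in a 6-endo-trig closure (ring C5–C6–C7–C8–C1–C9), the mode preferred by 2-oxohex-5-enyl radicals and reinforced here by the neopentyl internal carbon. The nucleophilic secondary C7 radical then adds to the enone terminus C10 in a 7-endo-trig Giese closure (ring C7–C10–C11–C3–C2–C1–C8), and the α-acetyl radical at C11 takes hydrogen from Bu3SnH. The closest known reaction types are stannane-mediated tandem cyclisations of α-halo-β-dicarbonyl compounds and the Mn(III)-mediated radical cascades of dearomatised acylphloroglucinols. C5 and C7 are set by the cage, since ring B can only form on the face of ring A that carries the C8 group and C7 can only reach C10 through its endo face. C11 is set by hydrogen transfer to the planar radical from the side of the C6 methylene, away from the C8 gem-dimethyl group. The step needs 6-endo over 5-exo closure and cyclisation faster than reduction of the C5 or C7 radical; this is secured by the polarity alternation (electrophilic radical on a plain vinyl group, nucleophilic radical on an enone), by slow stannane addition, by the cis relation of the two arms fixed in step 8, and by the absence of any other reachable electron-rich alkene.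

**Step 10**
Reactants: 14 cage methyl ketone
Product: 16 tertiary methyl oxalate at C12 [C11–C(CH3)2–OC(O)CO2CH3], epoxide retained, via bromomagnesium tertiary alkoxide 15 (not isolated)
Conditions: MeMgBr, anhydrous CeCl3, THF, −78 °C; then ClC(O)CO2Me, DMAP (cat.), −78 to 0 °C
Reagents that add atoms: methylmagnesium bromide, C[Mg]Br; methyl chlorooxoacetate, COC(=O)C(Cl)=O
Why: Organocerium 1,2-addition should go to the only unhindered ketone, the methyl ketone, without enolising C11, since the four other ketones are flanked by quaternary carbons; acylation of the alkoxide in the same flask gives the tertiary oxalate needed as radical precursor.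

**Step 11**
Reactants: 16 epoxy oxalate
Product: 17 cage with 3-methylbut-2-en-1-yl (prenyl) at C3 and the tertiary methyl oxalate at C12
Conditions: MeReO3 (5 mol %), PPh3 (1.5 equiv), PhH, 23 to 50 °C
Reagents that add atoms: none
Why: Methyltrioxorhenium-catalysed oxygen-atom transfer from the epoxide to triphenylphosphine (deoxygenation) unmasks the prenyl alkene under neutral conditions that leave the oxalate and the ketones alone.

**Step 12**
Reactants: 17 prenyl oxalate
Product: 18 target CNP0155129.1
Conditions: Bu3SnH (1.5 equiv) and AIBN (0.3 equiv) by syringe pump, PhMe (0.005 M), 110 °C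
Reagents that add atoms: none
Why: Dolan–MacMillan (Barton–McCombie-type) fragmentation of the tertiary methyl oxalate gives the tertiary C12 radical, which closes the cyclopentane by 5-exo-trig addition to C13 of the prenyl group; a Beckwith–Houk chair-like transition state places the new C13 substituent trans to C10 on C11, and the resulting tertiary radical is reduced by the stannane to the isopropyl group.

**Compound list**
1 | 2,4,6-trihydroxybenzophenone | O=C(c1ccccc1)c1c(O)cc(O)cc1O | starting material
2 | 4-benzoyl-2,2,6,6-tetrachloro-5-hydroxycyclohex-4-ene-1,3-dione | O=C1C(Cl)(Cl)C(=O)C(C(=O)c2ccccc2)=C(O)C1(Cl)Cl | intermediate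
3 | 1-bromo-3-methylbut-2-ene (prenyl bromide) | CC(C)=CCBr | starting material
4 | 4-benzoyl-2,2,6,6-tetrachloro-5-[(3-methylbut-2-en-1-yl)oxy]cyclohex-4-ene-1,3-dione | O=C1C(Cl)(Cl)C(=O)C(C(=O)c2ccccc2)=C(OCC=C(C)C)C1(Cl)Cl | intermediate
5 | 2-benzoyl-4,4,6,6-tetrachloro-2-(2-methylbut-3-en-2-yl)cyclohexane-1,3,5-trione | O=C1C(Cl)(Cl)C(=O)C(C(=O)c2ccccc2)(C(C)(C)C=C)C(=O)C1(Cl)Cl | intermediate
6 | 4-benzoyl-3,5-dihydroxy-4-(2-methylbut-3-en-2-yl)cyclohexa-2,5-dien-1-one | O=C1C=C(O)C(C(=O)c2ccccc2)(C(C)(C)C=C)C(O)=C1 | intermediate
7 | geranyl acetate | CC(C)=CCC/C(C)=C/COC(C)=O | starting material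
8 | (S)-6-benzoyl-2-geranyl-3,5-dihydroxy-6-(2-methylbut-3-en-2-yl)cyclohexa-2,4-dien-1-one | CC(C)=CCC/C(C)=C/CC1=C(O)C=C(O)[C@](C(=O)c2ccccc2)(C(C)(C)C=C)C1=O | intermediate
9 | but-3-yn-2-one | CC(=O)C#C | starting material
10 | (S)-6-benzoyl-2-geranyl-3,5-dihydroxy-6-(2-methylbut-3-en-2-yl)-4-(3-oxobut-1-en-2-yl)cyclohexa-2,4-dien-1-one | CC(C)=CCC/C(C)=C/CC1=C(O)C(C(=C)C(C)=O)=C(O)[C@](C(=O)c2ccccc2)(C(C)(C)C=C)C1=O | intermediate
11 | 2-benzoyl-6-chloro-6-geranyl-3-hydroxy-2-(2-methylbut-3-en-2-yl)-4-(3-oxobut-1-en-2-yl)cyclohex-3-ene-1,5-dione (C1 as in 10, C5 epimers) | CC(C)=CCC/C(C)=C/CC1(Cl)C(=O)C(C(=C)C(C)=O)=C(O)[C@](C(=O)c2ccccc2)(C(C)(C)C=C)C1=O | intermediate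
12 | 2-(bromomethyl)-3,3-dimethyloxirane (racemic) | CC1(C)OC1CBr | intermediate
13 | 2-benzoyl-6-chloro-4-[(3,3-dimethyloxiran-2-yl)methyl]-6-geranyl-2-(2-methylbut-3-en-2-yl)-4-(3-oxobut-1-en-2-yl)cyclohexane-1,3,5-trione (enone arm cis to the 2-methylbut-3-en-2-yl group) | CC(C)=CCC/C(C)=C/CC1(Cl)C(=O)[C@](CC2OC2(C)C)(C(=C)C(C)=O)C(=O)[C@](C(=O)c2ccccc2)(C(C)(C)C=C)C1=O | intermediate
14 | homoadamantane-2,4,9-trione: C1 benzoyl, C5 geranyl, C8 gem-dimethyl, C3 (3,3-dimethyloxiran-2-yl)methyl, C11 acetyl | CC(C)=CCC/C(C)=C/C[C@@]12C[C@H]3C[C@H](C(C)=O)[C@@](CC4OC4(C)C)(C1=O)C(=O)[C@@](C(=O)c1ccccc1)(C2=O)C3(C)C | intermediate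
15 | bromomagnesium alkoxide of the C12 tertiary alcohol derived from 14 | CC(C)=CCC/C(C)=C/C[C@@]12C[C@H]3C[C@H](C(C)(C)O[Mg]Br)[C@@](CC4OC4(C)C)(C1=O)C(=O)[C@@](C(=O)c1ccccc1)(C2=O)C3(C)C | intermediate
16 | C12 tertiary methyl oxalate, epoxide at the C3 side chain | CC(C)=CCC/C(C)=C/C[C@@]12C[C@H]3C[C@H](C(C)(C)OC(=O)C(=O)OC)[C@@](CC4OC4(C)C)(C1=O)C(=O)[C@@](C(=O)c1ccccc1)(C2=O)C3(C)C | intermediate
17 | C12 tertiary methyl oxalate, prenyl at C3 | CC(C)=CCC/C(C)=C/C[C@@]12C[C@H]3C[C@H](C(C)(C)OC(=O)C(=O)OC)[C@@](CC=C(C)C)(C1=O)C(=O)[C@@](C(=O)c1ccccc1)(C2=O)C3(C)C | intermediate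
18 | CNP0155129.1 | CC(C)=CCC/C(C)=C/C[C@@]12C[C@H]3C[C@@H]4C(C)(C)[C@@H](C(C)C)C[C@]4(C1=O)C(=O)[C@@](C(=O)c1ccccc1)(C2=O)C3(C)C | target

**Step count and risks**
Total steps: 12. Longest linear sequence: 11 (steps 1–6 and 8–12; step 7 is a one-step branch).

Steps most likely to fail:

- **Step 4 (Proposed new method).** The chiral catalyst may discriminate poorly between the two enantiotopic enol carbons, giving low enantiomeric purity, or allylation may continue at both C3 and C5. Fallback, from 6 back to 8: achiral Tsuji–Trost allylation of 6 with 7 [Pd(PPh3)4, Et3N, THF, 0 °C] gives the racemic geranyl dienone F1, which is resolved by preparative chromatography on a chiral stationary phase; the (S)-enantiomer is 8.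

- **Step 9 (key step).** Hydrogen may be transferred to the C5 or C7 radical before ring closure, the first closure may go 5-exo, or the ring may not reach the conformation that brings C7 to C10. Fallback, from 13 back to 14: the two closures are decoupled. Copper-catalysed atom-transfer radical cyclisation [CuCl, tris(2-pyridylmethyl)amine, 1,2-dichloroethane, 60 °C], which has no hydrogen donor, closes ring B and parks the chlorine on C7 to give the bicyclo[3.3.1]nonane C7-chloride F2. In a separate operation Bu3SnH/AIBN (slow addition, PhMe, 110 °C) regenerates the C7 radical, which closes onto C10 and is reduced to 14.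

- **Step 2.** Alkylation may occur on C1 instead of oxygen (giving the linear prenyl isomer), the [3,3] shift may stall because two adjacent quaternary carbons must form, or the benzoyl group may be lost by retro-Claisen cleavage. Fallback, from 2 directly to 5 without a new intermediate: molybdenum-catalysed allylic alkylation [Mo(CO)6 (cat.), tert-butyl 3-methylbut-2-en-1-yl carbonate, PhMe, 80 °C], in which a stabilised carbon nucleophile attacks the more substituted terminus of the allyl complex and so delivers the 2-methylbut-3-en-2-yl group to C1.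

**Further compounds**
F1 | step 4 | racemic 6-benzoyl-2-geranyl-3,5-dihydroxy-6-(2-methylbut-3-en-2-yl)cyclohexa-2,4-dien-1-one | CC(C)=CCC/C(C)=C/CC1=C(O)C=C(O)C(C(=O)c2ccccc2)(C(C)(C)C=C)C1=O
F2 | step 9 | bicyclo[3.3.1]nonane-2,4,9-trione with chlorine at C7 (C7 epimers), 3-oxobut-1-en-2-yl and (3,3-dimethyloxiran-2-yl)methyl at C3, benzoyl at C1, geranyl at C5 | CC(C)=CCC/C(C)=C/C[C@@]12CC(Cl)C(C)(C)[C@](C(=O)c3ccccc3)(C2=O)C(=O)[C@@](CC4OC4(C)C)(C(=C)C(C)=O)C1=O
F0 | step 2 | none | none
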